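**Retrosynthetic overview**
1. Target 10 comes from alcohol 9 by chemoselective O-sulfation of the primary hydroxyl (last step).
2. Alcohol 9 comes from α-hydroxy ketone 7 by ionic hydrogenation of the benzylic C=O, with loss of the two MOM groups in the same pot.
3. Key C–C disconnection, ArC(=O)–CH2OH: aldehyde 4 serves as a catalytic acyl anion (Breslow intermediate) that adds to formaldehyde 5, joining two carbonyl carbons.
4. Aldehyde 4 comes from 5-bromovanillin 1 by ring bromination, O-demethylation and bis-MOM protection.
5. No ring is formed; the benzene ring is carried through from 1.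

Assumption: the target has no stereocentre and no stereogenic double bond, so it is one achiral compound, no stereocontrol is needed, and it is made as the free hydrogen sulfate drawn.

**Step 1**
Reactants: 1 5-bromovanillin (3-bromo-4-hydroxy-5-methoxybenzaldehyde)
Product: 2 2,3-dibromo-4-hydroxy-5-methoxybenzaldehyde (5,6-dibromovanillin)
Conditions: Br2 (1.3 equiv), Fe powder (5 mol %), AcOH, rt → 50 °C
Reagents that add atoms: bromine, BrBr
Why: Iron-catalysed electrophilic aromatic bromination goes to the open position para to the methoxy group (between CHO and Br), which gives the 5,6-dibromovanillin pattern; no stereocentre.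

**Step 2**
Reactants: 2 2,3-dibromo-4-hydroxy-5-methoxybenzaldehyde
Product: 3 2,3-dibromo-4,5-dihydroxybenzaldehyde
Conditions: BBr3 (3 equiv), CH2Cl2, −78 °C → rt; then H2O
Reagents that add atoms: none
Why: Lewis-acid aryl methyl ether cleavage with BBr3, helped by the neighbouring phenol forming a cyclic borate, frees the catechol and leaves the aldehyde and both C–Br bonds intact after aqueous work-up.

**Step 3**
Reactants: 3 2,3-dibromo-4,5-dihydroxybenzaldehyde
Product: 4 2,3-dibromo-4,5-bis(methoxymethoxy)benzaldehyde
Conditions: MOMCl (2.5 equiv), iPr2NEt (3 equiv), CH2Cl2, 0 °C → rt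
Reagents that add atoms: chloromethyl methyl ether (MOMCl), COCCl
Why: Williamson-type O-alkylation of the two acidic phenols gives base-stable, acid-labile MOM ethers, which keep phenoxides out of the carbene step and are shed in step 5.

**Step 4**
Reactants: 4 2,3-dibromo-4,5-bis(methoxymethoxy)benzaldehyde; 5 paraformaldehyde
Product: 7 1-[2,3-dibromo-4,5-bis(methoxymethoxy)phenyl]-2-hydroxyethan-1-one, via Breslow enaminol 6 (not isolated)
Conditions: 3-benzyl-5-(2-hydroxyethyl)-4-methylthiazolium chloride (10 mol %), iPr2NEt (20 mol %), (CH2O)n (3 equiv), THF, 60 °C, sealed tube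
Reagents that add atoms: none
Why: NHC-catalysed cross-benzoin (hydroxymethylation): the thiazol-2-ylidene turns the aldehyde carbon of 4 into the nucleophilic Breslow enaminol 6, an acyl anion equivalent, which adds to the small, highly electrophilic formaldehyde while the ortho-bromine disfavours self-benzoin; the product is achiral.

**Step 5**
Reactants: 7 1-[2,3-dibromo-4,5-bis(methoxymethoxy)phenyl]-2-hydroxyethan-1-one
Product: 9 2-(2,3-dibromo-4,5-dihydroxyphenyl)ethan-1-ol, via trifluoroacetate ester 8 (not isolated)
Conditions: Et3SiH (6 equiv), TFA, 0 °C → 50 °C; then NaHCO3, MeOH/H2O, rt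
Reagents that add atoms: none
Why: Ionic hydrogenation (Kursanov–Parnes): TFA cleaves the MOM ethers (the oxocarbenium ion is reduced by the silane), and the p-hydroxyaryl ketone is taken to CH2 by two hydride transfers through the benzylic carbinol and a quinone-methide-type cation, while the primary OH is temporarily trifluoroacetylated and freed on bicarbonate work-up.

**Step 6**
Reactants: 9 2-(2,3-dibromo-4,5-dihydroxyphenyl)ethan-1-ol
Product: 10 2-(2,3-dibromo-4,5-dihydroxyphenyl)ethyl hydrogen sulfate
Conditions: H2SO4 (1.05 equiv), DCC (5 equiv), DMF, 0 °C, 30 min; filter, C18 reverse-phase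
Reagents that add atoms: sulfuric acid, OS(=O)(=O)O
Why: Carbodiimide-mediated sulfation (DCC/H2SO4) forms an O-sulfonyl isourea that the unhindered primary alcohol attacks much faster than the weakly nucleophilic, ortho-substituted, electron-poor phenols under these acidic, non-phenoxide conditions; no stereocentre.

**Compound list**
1 | 5-bromovanillin (3-bromo-4-hydroxy-5-methoxybenzaldehyde) | COc1cc(C=O)cc(Br)c1O | starting material
2 | 2,3-dibromo-4-hydroxy-5-methoxybenzaldehyde | COc1cc(C=O)c(Br)c(Br)c1O | intermediate
3 | 2,3-dibromo-4,5-dihydroxybenzaldehyde | O=Cc1cc(O)c(O)c(Br)c1Br | intermediate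
4 | 2,3-dibromo-4,5-bis(methoxymethoxy)benzaldehyde | COCOc1cc(C=O)c(Br)c(Br)c1OCOC | intermediate
5 | paraformaldehyde (source of formaldehyde) | C=O | starting material
6 | Breslow enaminol: [3-benzyl-5-(2-hydroxyethyl)-4-methylthiazol-2(3H)-ylidene][2,3-dibromo-4,5-bis(methoxymethoxy)phenyl]methanol | OC(c1cc(OCOC)c(OCOC)c(Br)c1Br)=C1SC(CCO)=C(C)N1Cc1ccccc1 | intermediate (not isolated)
7 | 1-[2,3-dibromo-4,5-bis(methoxymethoxy)phenyl]-2-hydroxyethan-1-one | COCOc1cc(C(=O)CO)c(Br)c(Br)c1OCOC | intermediate
8 | 2-(2,3-dibromo-4,5-dihydroxyphenyl)ethyl trifluoroacetate | O=C(OCCc1cc(O)c(O)c(Br)c1Br)C(F)(F)F | intermediate (not isolated)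
9 | 2-(2,3-dibromo-4,5-dihydroxyphenyl)ethan-1-ol | OCCc1cc(O)c(O)c(Br)c1Br | intermediate
10 | 2-(2,3-dibromo-4,5-dihydroxyphenyl)ethyl hydrogen sulfate | O=S(=O)(O)OCCc1cc(O)c(O)c(Br)c1Br | target

**Total step count:** 6
**Longest linear sequence:** 6 steps (1 → 10)

**Three steps most likely to fail, with fallbacks**

Step 4 (carbene-catalysed hydroxymethylation of a hindered, ortho-bromo, electron-rich aldehyde). If 4 is recovered or benzoin/formose products dominate, change from the catalytic acyl anion to a stoichiometric sulfur-ylide C1 donor. The fallback sets out from 4: Corey–Chaykovsky reaction with Me3S+ I−/NaH (DMSO–THF, 0 °C → rt) gives rac-2-[2,3-dibromo-4,5-bis(methoxymethoxy)phenyl]oxirane F1. Treating F1 with Et3SiH/TFA (0 °C → rt) opens the epoxide at the benzylic carbon, delivers hydride there and removes the MOM groups. It passes through trifluoroacetate 8 and, after bicarbonate work-up, comes back to the route at 9, bypassing ketone 7.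

Step 5 (cationic deoxygenation next to an α-oxygen on a dibrominated ring). If the reduction stalls at the carbinol or gives Friedel–Crafts oligomers, change to a non-cationic diazene deoxygenation. The fallback sets out from 7: condensation with TsNHNH2 (EtOH, 50 °C) gives N'-{1-[2,3-dibromo-4,5-bis(methoxymethoxy)phenyl]-2-hydroxyethylidene}-4-methylbenzenesulfonohydrazide F2. Reduction with catecholborane (CHCl3, 0 °C), then NaOAc·3H2O at reflux (Kabalka variant of the Caglioti reduction), gives 2-[2,3-dibromo-4,5-bis(methoxymethoxy)phenyl]ethan-1-ol F3. HCl in MeOH (rt) removes the MOM groups and the fallback comes back to the route at 9.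

Step 6 (primary alcohol versus two free phenols). If phenol sulfation competes, change from direct chemoselective sulfation to transient catechol protection. The fallback sets out from 9: PhB(OH)2 (1.0 equiv, toluene, Dean–Stark) gives the cyclic boronate 2-(6,7-dibromo-2-phenyl-1,3,2-benzodioxaborol-5-yl)ethan-1-ol F4. SO3·pyridine (2 equiv, DMF, 0 °C → rt) sulfates the only free hydroxyl to give 2-(6,7-dibromo-2-phenyl-1,3,2-benzodioxaborol-5-yl)ethyl hydrogen sulfate F5. Aqueous methanol work-up hydrolyses the boronate ester and the fallback comes back to the route at 10.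

**Further compounds**
F1 | step 4 | rac-2-[2,3-dibromo-4,5-bis(methoxymethoxy)phenyl]oxirane | COCOc1cc(C2CO2)c(Br)c(Br)c1OCOC
F2 | step 5 | N'-{1-[2,3-dibromo-4,5-bis(methoxymethoxy)phenyl]-2-hydroxyethylidene}-4-methylbenzenesulfonohydrazide (E/Z mixture) | Cc1ccc(cc1)S(=O)(=O)NN=C(CO)c1cc(OCOC)c(OCOC)c(Br)c1Br
F3 | step 5 | 2-[2,3-dibromo-4,5-bis(methoxymethoxy)phenyl]ethan-1-ol | OCCc1cc(OCOC)c(OCOC)c(Br)c1Br
F4 | step 6 | 2-(6,7-dibromo-2-phenyl-1,3,2-benzodioxaborol-5-yl)ethan-1-ol | OCCc1cc2OB(c3ccccc3)Oc2c(Br)c1Br
F5 | step 6 | 2-(6,7-dibromo-2-phenyl-1,3,2-benzodioxaborol-5-yl)ethyl hydrogen sulfate | O=S(=O)(O)OCCc1cc2OB(c3ccccc3)Oc2c(Br)c1Br
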